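Watching the birch run, I looked for one number that stayed nearly constant while the electrophile fell.

| flask | electrophile | nucleophile | scavenger | protic impurity | remark | time |
|---|---|---|---|---|---|---|
| birch | 0.30 M | 0.18 M | 0.20 M | 0.20 M | run made earlier |  |
| south | 0.20 M | 0.180 M | 0.200 M | 0.200 M |  | 1.0 h |
| north | 0.20 M | 0.180 M | 0.400 M | 0.200 M |  | 1.0 h |

birch run (percent of the electrophile charged)

| time / min | electrophile / % | target / % |
|---|---|---|
| 1.50 | 83.0 | 3.9 |
| 4.00 | 64.5 | 8.3 |
| 8.00 | 47.9 | 12.5 |
| 12.0 | 38.4 | 14.0 |

(standard deviation of a reading: 0.3 percentage points)

- part of the electrophile that has reacted at the end, south
- part of the electrophile that has reacted at the end, north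
- what raising the concentration of scavenger from its lowest to its highest value here does to the part of the electrophile that has reacted (changes below 5 percentage points count as none) (it falls / no change / it rises)

I took the charged electrophile over what was left, subtracted one, and divided by the charge c and the time t. In birch this gave 0.455 /M/min at the first reading and 0.446 /M/min at the last, so I carried the last as the apparent second-order loss constant k.

At the bench this becomes a rule of thumb: as long as the loss stays second order in electrophile with k unchanged, a dose D = k·c·t leaves the fraction 1/(1+D). Half is gone at a dose of one, and well above one, each power of ten in dose takes about one power of ten off what is left. South had a dose of 5.35, and the base-ten logarithm of one plus that dose is 0.803, so I expected 15.8% of its electrophile left and 84.2% reacted.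

The border was plain from a ratio. South ran 5.00 times as long as the last birch reading, with 0.667 of the electrophile charge of birch, which gave it 3.33 times the dose of 1.60 that birch had reached, and there the rule was extrapolation. North had twice the scavenger of birch, which no run had varied, so my equal figure for north was a guess.

The forecast put south at 85% and north at 85%, with no change between them, slightly above my south figure, from a decay it called “cleanly linear, giving second order in electrophile”.

The flasks gave 85.3% for south and 85.6% for north, no change, a shift of 0.38 percentage points.

    nucleophile + acid set free ⇌ idle adduct, settled at all times (K = 4.40 /M)
    acid set free + scavenger → scavenged by-product (k = 0.180 /M/s)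
    nucleophile + protic impurity → quenched reagent (k = 0.00290 /M/s)
    electrophile + nucleophile → acid set free + target (k = 0.00300 /M/s)
    nucleophile + acid set free ⇌ protonated nucleophile, settled at all times (K = 4000 /M)
    2 electrophile → self-condensation product (k = 0.00290 /M/s)

South kept 15% of its electrophile against my 15.8%. North read at 40 min had a dose of 3.56, which gives 21.9% left, and that flask held 20%. In north at 0.209 h, electrophile went to self-condensation product 2.4 times as fast as to target. At 1.00 h, north held 59.7% of its charged electrophile as self-condensation product against 26.0% as target.

The runs were generated by integration with made-up constants, noise included.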